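I start from a ratio, free base charged over electrophile charged, which I call the base cover, w: 0.300 in elm and 0.450 in oak. In my reckoning it marks how far the reaction gets before its acid goes to another taker.

- elm: electrophile 0.10 M; nucleophile 0.200 M; free base 0.0300 M; time 2.5 min
- oak: electrophile 0.10 M; nucleophile 0.200 M; free base 0.0450 M; time 2.5 min

    electrophile + nucleophile → acid set free + target (k1 = 0.0577 /M/s)
    nucleophile + acid set free ⇌ protonated nucleophile, settled at all times (K2 = 347 /M)
    acid set free + free base ⇌ salt of the base, settled at all times (K3 = 31900 /M)
    free base + target ⇌ idle adduct, settled at all times (K4 = 47 /M)
    target ⇌ isomer of the product (K5 = 2.08, k5 = 0.00452 /s)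

- what is said of target includes idle adduct
- run time (elm): 2.5 min

1. part of the electrophile that has reacted at the end, elm
2. part of the electrophile that has reacted at the end, oak
3. what raising the concentration of free base from its lowest to its highest value here does to the part of the electrophile that has reacted (changes below 5 percentage points count as none) (no change / it rises / it falls)

I reckon in fractions of the electrophile charge, the limiting reagent. Let f be the part reacted, b the nucleophile charged over electrophile charged, 2.00, and τ the clock, the first step's rate constant times electrophile charged times time, 0.866 at the end.

In the first instants the acid set free goes to free base, because binding constant times charge in elm is 960 for free base against 69 for nucleophile. Each electrophile then costs one nucleophile, and f grows as (1 − f)(b − f), plain second order. That stretch ends at f = w and uses 0.194 of the clock in elm and 0.343 in oak.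

Past f = w, I book each further acid onto nucleophile as protonated nucleophile. Nucleophile now pays two per electrophile, and f grows as (1 − f)(b + w − 2f). Joining this second solution to the first at f = w and running out the clock gives 69.1 % in elm and 71.3 % in oak. The gap of 2.2 percentage points is under the 5 points that counts, so I say no change. Free target meanwhile turns into its isomer, with a half-life of 2.6 min by the forward rate alone, but my rate of f has no term for that.

The forecast says no change, and its numbers stand slightly below mine; it too has “the excess acid protonates nucleophile”.

| Flask | w | Mine | Forecast | Simulation |
|---|---|---|---|---|
| elm | 0.300 | 69.1 % | 68.3 % | 68.5 % |
| oak | 0.450 | 71.3 % | 70.1 % | 70.1 % |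

The simulated change is 1.7 points, so the answer is no change. In elm the first step ran on past the cover: at 1.25 min the part reacted stood at 49.9 %, with 4.98 % of the charged free base unbound. In elm by 2.50 min protonated nucleophile held 0.395 of the electrophile charge, against 0.385 for part reacted less cover, while isomer of the product had reached 20.2 % of the electrophile charged.

A neighbour flask, oak with 0.040 M of electrophile, has a cover of 1.12, so in my reckoning the first stretch runs to the end. With b = 5.00 and τ = 0.346 it gives 78.9 %; the simulation gives 78.5 %.

The rate constants are those of an exercise; the run is a simulation.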